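**Assumption:** the target has no stereocentre or other stereogenic element (it is achiral), so no enantiocontrol is needed.

## Retrosynthetic overview

1. The free CO2H on the heptyl ring comes from a last-step oxidation of an aryl aldehyde; the 6-OMe comes from methylation of the chelated ortho-OH after the rings are joined.
2. The depside ester C–O bond is cut to 2,4-dimethoxy-6-pentylbenzoic acid and 2-heptyl-4,6-dihydroxybenzaldehyde, which acylates only at the non-chelated 4-OH.
3. Each ring–CHO bond is cut by Vilsmeier formylation of a 5-alkylresorcinol derivative.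
4. Key disconnection: both aryl–C(sp3) side-chain bonds. 1-Bromo-3,5-dimethoxybenzene is the electrophile; pentanal and heptanal are used as carbonyl-carbon nucleophiles through their N–H hydrazones (Ni catalysis, loss of N2).
5. No ring is built; both benzene rings come from the same aryl bromide.

## Route

Step 1
Reactants: 1 1-bromo-3,5-dimethoxybenzene; 2 pentanal
Product: 4 1,3-dimethoxy-5-pentylbenzene, via pentanal hydrazone 3 (not isolated)
Conditions: N2H4·H2O (3 equiv), THF, 0 °C to rt, excess N2H4/H2O stripped; then 1, Ni(cod)2 (10 mol %), PMe3 (20 mol %), K3PO4 (2 equiv), dioxane, 80 °C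
Reagents that add atoms: hydrazine hydrate, NN.O (its N atoms sit in 3 only and leave as N2)
Why: Proposed new method: Ni(0)-catalysed Wolff–Kishner-type cross-coupling in which the N–H hydrazone 3 acts as an umpoled carbonyl (an acyl-anion equivalent at the alkane oxidation level) — oxidative addition of 1 to Ni(0), base-assisted N-binding and deprotonation of 3, 1,3-H shift and loss of N2 give an aryl–Ni–CH2Bu species that reductively eliminates to join two normally electrophilic carbons; the closest known reaction type is the Ni/PMe3-catalysed coupling of aryl-aldehyde N–H hydrazones with aryl halides, extended here to an n-alkyl hydrazone, where β-hydride elimination and azine formation are the risks.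

Step 2
Reactants: 4 1,3-dimethoxy-5-pentylbenzene
Product: 6 2,4-dimethoxy-6-pentylbenzaldehyde, via aryl iminium salt 5 (not isolated)
Conditions: POCl3 (1.5 equiv), DMF, 0 to 80 °C; then ice/H2O
Reagents that add atoms: N,N-dimethylformamide, CN(C)C=O (formyl carbon); water, O (formyl oxygen); phosphoryl chloride, O=P(Cl)(Cl)Cl (counter-ion of 5 only)
Why: Vilsmeier–Haack formylation of a resorcinol dimethyl ether goes para to one OMe and ortho to the other, next to the alkyl group, rather than at the crowded position between the two OMe groups.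

Step 3
Reactants: 6 2,4-dimethoxy-6-pentylbenzaldehyde
Product: 7 2,4-dimethoxy-6-pentylbenzoic acid
Conditions: NaClO2, NaH2PO4, 2-methyl-2-butene, t-BuOH/THF/H2O, rt
Reagents that add atoms: sodium chlorite, [Na+].[O-]Cl=O
Why: Pinnick oxidation converts the hindered aryl aldehyde to the acid under mild buffered conditions, with the alkene trapping HOCl so the electron-rich ring is not chlorinated.

Step 4
Reactants: 1 1-bromo-3,5-dimethoxybenzene; 8 heptanal
Product: 10 1-heptyl-3,5-dimethoxybenzene, via heptanal hydrazone 9 (not isolated)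
Conditions: N2H4·H2O (3 equiv), THF, 0 °C to rt, excess N2H4/H2O stripped; then 1, Ni(cod)2 (10 mol %), PMe3 (20 mol %), K3PO4 (2 equiv), dioxane, 80 °C
Reagents that add atoms: hydrazine hydrate, NN.O (its N atoms sit in 9 only and leave as N2)
Why: Proposed new method: the same Ni(0)-catalysed Wolff–Kishner-type cross-coupling as in step 1, with hydrazone 9 as the umpoled heptanal carbon (oxidative addition of 1, N-binding and deprotonation of 9, N2 loss to aryl–Ni–CH2-hexyl, reductive elimination); the closest known reaction type is the Ni/PMe3 coupling of aryl-aldehyde N–H hydrazones with aryl halides.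

Step 5
Reactants: 10 1-heptyl-3,5-dimethoxybenzene
Product: 11 5-heptylbenzene-1,3-diol
Conditions: BBr3 (3 equiv), CH2Cl2, −78 °C to rt; H2O quench
Reagents that add atoms: none
Why: Lewis-acid ether cleavage (BBr3 demethylation) of both aryl methyl ethers, with no other sensitive group present.

Step 6
Reactants: 11 5-heptylbenzene-1,3-diol
Product: 13 2-heptyl-4,6-dihydroxybenzaldehyde, via aryl iminium salt 12 (not isolated)
Conditions: POCl3 (1.2 equiv), DMF, 0 °C to rt; then H2O, 50 °C
Reagents that add atoms: N,N-dimethylformamide, CN(C)C=O (formyl carbon); water, O (formyl oxygen); phosphoryl chloride, O=P(Cl)(Cl)Cl (counter-ion of 12 only)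
Why: Vilsmeier–Haack formylation of a 5-alkylresorcinol occurs ortho to the alkyl group and ortho/para to the two hydroxyls, as is standard for olivetol-type substrates.

Step 7
Reactants: 7 2,4-dimethoxy-6-pentylbenzoic acid; 13 2-heptyl-4,6-dihydroxybenzaldehyde
Product: 15 4-formyl-3-heptyl-5-hydroxyphenyl 2,4-dimethoxy-6-pentylbenzoate, via mixed trifluoroacetic anhydride 14 (not isolated)
Conditions: TFAA (4 equiv), toluene, rt
Reagents that add atoms: trifluoroacetic anhydride, O=C(OC(=O)C(F)(F)F)C(F)(F)F (its CF3CO group sits in 14 only)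
Why: TFAA-mediated depside esterification — the hindered, electron-rich acid is activated as its mixed anhydride/acylium and acylates the free 4-OH, while the 6-OH is deactivated by its hydrogen bond to the aldehyde.

Step 8
Reactants: 15 4-formyl-3-heptyl-5-hydroxyphenyl 2,4-dimethoxy-6-pentylbenzoate
Product: 16 4-formyl-3-heptyl-5-methoxyphenyl 2,4-dimethoxy-6-pentylbenzoate
Conditions: MeI (3 equiv), K2CO3 (1.5 equiv), DMF, rt
Reagents that add atoms: iodomethane, CI
Why: Williamson O-methylation of the remaining chelated phenol; the 2,6-disubstituted aroyl ester is too hindered to be cleaved by carbonate under anhydrous conditions.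

Step 9
Reactants: 16 4-formyl-3-heptyl-5-methoxyphenyl 2,4-dimethoxy-6-pentylbenzoate
Product: 17 4-[(2,4-dimethoxy-6-pentylbenzoyl)oxy]-2-heptyl-6-methoxybenzoic acid (CNP0206304.0)
Conditions: NaClO2, NaH2PO4, 2-methyl-2-butene, t-BuOH/THF/H2O, 0 °C to rt
Reagents that add atoms: sodium chlorite, [Na+].[O-]Cl=O
Why: Pinnick oxidation turns the aldehyde into the free acid at pH about 4, which leaves the aryl ester and methyl ethers intact.

## Compound list

1 | 1-bromo-3,5-dimethoxybenzene | COc1cc(Br)cc(OC)c1 | starting material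
2 | pentanal | CCCCC=O | starting material
3 | pentanal hydrazone, (E)-pentylidenehydrazine (formed in situ) | CCCC/C=N/N | intermediate
4 | 1,3-dimethoxy-5-pentylbenzene | CCCCCc1cc(OC)cc(OC)c1 | intermediate
5 | N-[(2,4-dimethoxy-6-pentylphenyl)methylidene]-N-methylmethanaminium dichlorophosphate (formed in situ) | CCCCCc1cc(OC)cc(OC)c1C=[N+](C)C.[O-]P(=O)(Cl)Cl | intermediate
6 | 2,4-dimethoxy-6-pentylbenzaldehyde | CCCCCc1cc(OC)cc(OC)c1C=O | intermediate
7 | 2,4-dimethoxy-6-pentylbenzoic acid | CCCCCc1cc(OC)cc(OC)c1C(=O)O | intermediate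
8 | heptanal | CCCCCCC=O | starting material
9 | heptanal hydrazone, (E)-heptylidenehydrazine (formed in situ) | CCCCCC/C=N/N | intermediate
10 | 1-heptyl-3,5-dimethoxybenzene | CCCCCCCc1cc(OC)cc(OC)c1 | intermediate
11 | 5-heptylbenzene-1,3-diol | CCCCCCCc1cc(O)cc(O)c1 | intermediate
12 | N-[(2-heptyl-4,6-dihydroxyphenyl)methylidene]-N-methylmethanaminium dichlorophosphate (formed in situ) | CCCCCCCc1cc(O)cc(O)c1C=[N+](C)C.[O-]P(=O)(Cl)Cl | intermediate
13 | 2-heptyl-4,6-dihydroxybenzaldehyde | CCCCCCCc1cc(O)cc(O)c1C=O | intermediate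
14 | 2,4-dimethoxy-6-pentylbenzoic trifluoroacetic anhydride (formed in situ) | CCCCCc1cc(OC)cc(OC)c1C(=O)OC(=O)C(F)(F)F | intermediate
15 | 4-formyl-3-heptyl-5-hydroxyphenyl 2,4-dimethoxy-6-pentylbenzoate | CCCCCCCc1cc(OC(=O)c2c(CCCCC)cc(OC)cc2OC)cc(O)c1C=O | intermediate
16 | 4-formyl-3-heptyl-5-methoxyphenyl 2,4-dimethoxy-6-pentylbenzoate | CCCCCCCc1cc(OC(=O)c2c(CCCCC)cc(OC)cc2OC)cc(OC)c1C=O | intermediate
17 | 4-[(2,4-dimethoxy-6-pentylbenzoyl)oxy]-2-heptyl-6-methoxybenzoic acid | CCCCCCCc1cc(OC(=O)c2c(CCCCC)cc(OC)cc2OC)cc(OC)c1C(=O)O | target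

## Step count and risks

Total steps: 9. Longest linear sequence: 6 (steps 4, 5, 6, 7, 8, 9; the other branch, steps 1, 2, 3, 7, 8, 9, is equally long).

Steps most likely to fail:

**Step 1 (key coupling, pentyl chain).** An n-alkyl N–H hydrazone may give azine, or the alkyl–Ni intermediate may β-hydride eliminate, leaving reduced arene. The fallback sets out from 1 and keeps an acyl-anion-type nucleophile but changes both metal and nucleophile. Pd-catalysed C-arylation of the nitronate of commercial 1-nitropentane with 1 (Pd2(dba)3, 2-(di-tert-butylphosphino)-2'-methylbiphenyl, Cs2CO3, DME, 50 °C) gives racemic 1,3-dimethoxy-5-(1-nitropentyl)benzene F1. Radical denitration of its benzylic nitro group (Bu3SnH, AIBN, toluene, 110 °C) comes back to the route at 4.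

**Step 4 (key coupling, heptyl chain).** This has the same failure modes as step 1. The fallback sets out from 1 and 8 and replaces the hydrazone carbanion by a Pd-carbene coupling. Heptanal 8 with TsNHNH2 (MeOH, rt) gives heptanal N-tosylhydrazone F2. Pd-catalysed coupling with 1 (Pd2(dba)3, XPhos, LiOt-Bu, dioxane, 100 °C; diazoalkane, Pd-carbene, aryl migration, β-hydride elimination) gives (E)-1-(hept-1-en-1-yl)-3,5-dimethoxybenzene F3. Hydrogenation (H2, Pd/C, EtOAc) returns to the route at 10.

**Step 7 (selective acylation of the diol with a very hindered acid).** Bis-acylation or sluggish coupling is possible. The fallback sets out from 13 and differentiates the two phenols by protection before the rings are joined.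
- MOMCl/i-Pr2NEt (CH2Cl2, 0 °C) protects the non-chelated 4-OH to give 2-heptyl-6-hydroxy-4-(methoxymethoxy)benzaldehyde F4.
- MeI/K2CO3 (DMF) gives 2-heptyl-6-methoxy-4-(methoxymethoxy)benzaldehyde F5.
- Aqueous HCl/THF (50 °C) gives 2-heptyl-4-hydroxy-6-methoxybenzaldehyde F6.
- The single phenol of F6 is then esterified with 7 (TFAA, toluene, again through 14), coming back to the route at 16 and bypassing step 8 as well.

## Further compounds

F1 | step 1 | 1,3-dimethoxy-5-(1-nitropentyl)benzene (racemic) | CCCCC(c1cc(OC)cc(OC)c1)[N+](=O)[O-]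
F2 | step 4 | heptanal N-tosylhydrazone, (E)-N'-heptylidene-4-methylbenzenesulfonohydrazide | CCCCCC/C=N/NS(=O)(=O)c1ccc(C)cc1
F3 | step 4 | (E)-1-(hept-1-en-1-yl)-3,5-dimethoxybenzene | CCCCC/C=C/c1cc(OC)cc(OC)c1
F4 | step 7 | 2-heptyl-6-hydroxy-4-(methoxymethoxy)benzaldehyde | CCCCCCCc1cc(OCOC)cc(O)c1C=O
F5 | step 7 | 2-heptyl-6-methoxy-4-(methoxymethoxy)benzaldehyde | CCCCCCCc1cc(OCOC)cc(OC)c1C=O
F6 | step 7 | 2-heptyl-4-hydroxy-6-methoxybenzaldehyde | CCCCCCCc1cc(O)cc(OC)c1C=O
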